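**Retrosynthetic overview**

1. Biogenetic numbering is used: N–C1–C2–C3=C4, C5 (ketone), C6, C7, C8, C15 (Me, OAc), C14, C13 (OAc), quaternary C12, C11–C10–C9–N. Ring A is the cyclohexane C7/C8/C15/C14/C13/C12, ring B the cyclopentanone C4/C5/C6/C7/C12, ring C the azonine. The target is (7S,12S,13S,15S) with an E C3=C4 bond.
2. Late disconnections: the C15 acetate, then N–C9 (ring C, intramolecular N-alkylation). Ring B with its C5 ketone, the E C3=C4 bond and the C4–C12 bond comes from a gold-catalysed semipinacol ring expansion of a 1-alkynylcyclobutanol (C12 migrates from C5 to C4). The cis C13/C15 diol comes from an OH-directed epoxidation and hydride opening.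
3. Key disconnection: ring A by an enantioselective endo Diels–Alder reaction of 2-(3-chloropropyl)cyclobut-2-enone (C5, C6, C7, C12) with (E)-1-silyloxy-3-methylbutadiene (C13, C14, C15, C8).
4. Enabling feature: ring A carries O on C13 and Me plus O on C15, the 1,3-pattern of a 1-oxy-3-methyl diene. It is fused through C7–C12 to ring B, where only C4 separates the quaternary C12 from the C5 carbonyl. Deleting C4 turns C7=C12 into the strained, carbonyl-activated double bond of a cyclobutenone, and the exocyclic enone C5(=O)–C4=C3 is what strain-driven re-insertion of C4 as an alkyne carbon gives back.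
5. Ring order: four-membered ring (dienophile), ring A (key step), ring B (ring expansion), ring C (N-alkylation).

Key step: step 5

Remark: the facial sense of the oxazaborolidinium catalyst on a 2-alkylcyclobutenone depends on the enantiomer used; one calibration run settles the choice.

**Route**

Step 1
Reactants: 1 ethoxyacetylene; 2 1-chloro-3-iodopropane
Product: 4 5-chloro-1-ethoxypent-1-yne, via lithium ethoxyacetylide 3 (not isolated)
Conditions: n-BuLi, THF, –78 °C; then 2, HMPA, –78 °C → rt
Reagents that add atoms: none
Why: SN2 alkylation of a lithium alkoxyacetylide should occur at the iodide and leave the chloride as the latent C9 electrophile.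

Step 2
Reactants: 4 5-chloro-1-ethoxypent-1-yne; 5 acetyl chloride
Product: 7 2-(3-chloropropyl)-3-ethoxycyclobut-2-en-1-one, via ketene 6 (not isolated)
Conditions: Et3N, Et2O, 0 °C → rt, slow addition of 5
Reagents that add atoms: none
Why: In this ketene–ynol ether [2+2] cycloaddition the ketene carbonyl carbon should bond to the nucleophilic β-carbon of the ynol ether, which puts the chloropropyl chain on the carbon next to the carbonyl.

Step 3
Reactants: 7 2-(3-chloropropyl)-3-ethoxycyclobut-2-en-1-one
Product: 9 2-(3-chloropropyl)cyclobut-2-en-1-one, via cyclobutenol 8 (not isolated)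
Conditions: i-Bu2AlH, Et2O, –78 °C; then 1 M HCl, 0 °C, short contact; used as a cold solution
Reagents that add atoms: water, O
Why: 1,2-Reduction of the vinylogous ester followed by acid-induced allylic transposition and hydrolysis (Stork–Danheiser-type enone transposition) should move the carbonyl to the former ethoxy carbon, so the chain sits on the α-carbon of the cyclobutenone.

Step 4
Reactants: 10 3-methylbut-2-enal (prenal)
Product: 11 (E)-tert-butyldimethyl[(3-methylbuta-1,3-dien-1-yl)oxy]silane
Conditions: TBSOTf, Et3N, Et2O, 0 °C → rt
Reagents that add atoms: tert-butyldimethylsilyl triflate, CC(C)(C)[Si](C)(C)OS(=O)(=O)C(F)(F)F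
Why: γ-Deprotonation with O-silylation of the enal (vinylogous silyl enol ether formation) should give the E-configured 1-silyloxy diene.

Step 5
Reactants: 9 2-(3-chloropropyl)cyclobut-2-en-1-one; 11 (E)-1-silyloxy-3-methyl diene
Product: 12 cis-fused 5-(tert-butyldimethylsilyloxy)-6-(3-chloropropyl)-3-methylbicyclo[4.2.0]oct-3-en-7-one (OTBS at C13 cis to the carbonyl carbon C5 on C12, trans to the chloropropyl chain)
Conditions: B-(o-tolyl)oxazaborolidine from α,α-diphenylprolinol (20 mol%, of the handedness that delivers 12), Tf2NH (18 mol%), CH2Cl2, –78 → –40 °C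
Reagents that add atoms: none
Why: The oxazaborolidinium ion binds the cyclobutenone carbonyl and lowers the LUMO of C7=C12, and a concerted, asynchronous [4+2] cycloaddition follows in which C8, the most nucleophilic diene terminus, bonds to the β-carbon C7 ahead of C13 bonding to the α-carbon C12. The closest known reaction type is the Lewis-acid- and chiral-oxazaborolidinium-catalysed endo Diels–Alder reaction of cyclobutenones and other cycloalkenones with 1-oxygenated dienes. Ring A is closed by intermolecular [4+2] cycloaddition of a four-carbon and a two-carbon component, both bonds being made suprafacially. C7 and C12 become cis because both bonds form on one face of the ring-held Z-alkene, C13 is set by the endo transition state with the E-diene (OTBS cis to C5, trans to the chain), and the absolute configuration is set by the catalyst shielding one face of the bound enone. The step needs regio-, endo- and facial selectivity: the first comes from the matched donors of the diene (O on C13, Me on C15) against the α-carbonyl polarisation of the dienophile, the second from overlap with the single ring-held carbonyl, the third from the catalyst. The strain of the cyclobutenone, relieved as C7 and C12 rehybridise, is what should let a hindered α-alkyl dienophile form the quaternary centre at low temperature.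

Step 6
Reactants: 13 but-3-yn-1-amine
Product: 14 N-(but-3-yn-1-yl)-2-(trimethylsilyl)ethanesulfonamide
Conditions: 2-(trimethylsilyl)ethanesulfonyl chloride (SESCl), Et3N, CH2Cl2, 0 °C
Reagents that add atoms: 2-(trimethylsilyl)ethanesulfonyl chloride, C[Si](C)(C)CCS(=O)(=O)Cl
Why: N-Sulfonylation of a primary amine installs a nitrogen protecting group that is inert to organolithium, hydride and gold and is removed by fluoride.

Step 7
Reactants: 14 N-(but-3-yn-1-yl)-SES-amide
Product: 15 N-(but-3-yn-1-yl)-N-methyl-2-(trimethylsilyl)ethanesulfonamide
Conditions: MeI, K2CO3, DMF, rt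
Reagents that add atoms: iodomethane, CI
Why: N-Alkylation of the acidic sulfonamide N–H puts in the N-methyl group and leaves no N–H that could add to the gold-activated alkyne in step 13.

Step 8
Reactants: 12 cyclobutanone adduct; 15 N-methyl-SES alkyne
Product: 17 alkynyl cyclobutanol (12 with C5 carrying OH and the 4-[methyl(SES)amino]but-1-ynyl group), via lithium acetylide 16 (not isolated)
Conditions: n-BuLi, THF, –78 °C; then 12, –78 °C; NH4Cl (aq)
Reagents that add atoms: none
Why: 1,2-Addition of a lithium acetylide to the strained cyclobutanone should be fast and is expected from the face anti to ring A; the configuration at C5 is of no consequence because C5 becomes a carbonyl carbon again in step 13.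

Step 9
Reactants: 17 alkynyl cyclobutanol silyl ether
Product: 18 diol (free C13–OH and C5–OH)
Conditions: Bu4NF, THF, 0 °C → rt
Reagents that add atoms: none
Why: Fluoride desilylation frees the allylic C13 hydroxyl; the SES sulfonamide (cleaved only on heating) and the primary chloride should survive.

Step 10
Reactants: 18 diol
Product: 19 epoxy diol (C14–C15 epoxide oxygen cis to C13–OH)
Conditions: VO(acac)2 (5 mol%), t-BuOOH, CH2Cl2, 0 °C → rt
Reagents that add atoms: tert-butyl hydroperoxide, CC(C)(C)OO
Why: In this hydroxyl-directed epoxidation the vanadium alkoxide of the allylic C13–OH delivers oxygen to the syn face of C14=C15, which sets the C15–O bond cis to C13–O; the alkyne and sulfonamide are inert.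

Step 11
Reactants: 19 epoxy diol
Product: 20 triol (C13–OH and tertiary C15–OH cis, C15 methyl trans)
Conditions: LiEt3BH, THF, 0 °C
Reagents that add atoms: none
Why: SN2 hydride opening of the trisubstituted epoxide at the secondary carbon C14 (trans-diaxial, Fürst–Plattner) leaves the C15–O bond untouched, and LiEt3BH does not reduce the alkyne and attacks a primary chloride only slowly at 0 °C.

Step 12
Reactants: 20 triol
Product: 21 C13 monoacetate
Conditions: Ac2O, pyridine, DMAP (cat.), CH2Cl2, 0 °C
Reagents that add atoms: acetic anhydride, CC(=O)OC(C)=O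
Why: Selective acylation of the only secondary hydroxyl installs the C13 acetate of the target and masks an OH that could otherwise add 5-exo to the activated alkyne in step 13.

Step 13
Reactants: 21 alkynyl cyclobutanol monoacetate
Product: 22 cis-hydrindanone with C5 ketone and E-configured C4=C3 alkylidene (C2 cis to C12)
Conditions: Ph3PAuNTf2 (5 mol%), CH2Cl2, rt
Reagents that add atoms: none
Why: In this semipinacol ring expansion catalysed by monovalent gold, π-activation of the alkyne triggers an anti 1,2-shift of the more substituted cyclobutane carbon C12 (with retention) from C5 to C4 while C5 becomes the ketone, driven by release of cyclobutane strain, and protodeauration with retention gives the E-alkylidene.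

Step 14
Reactants: 22 SES-protected amino chloride enone
Product: 24 tricyclic azonine hydroxy acetate (15-O-deacetyl target), via amino chloride 23 (not isolated)
Conditions: CsF, DMF, 90 °C; then NaI, K2CO3, MeCN (dilution to 0.002 M), 70 °C
Reagents that add atoms: none
Why: Fluoride-induced fragmentation of the SES group frees the secondary N-methylamine, which should close ring C by intramolecular SN2 displacement at C9 (iodide formed in situ), the two chains being held close by the cis arrangement of C2 and C12 about C4=C3.

Step 15
Reactants: 24 tricyclic hydroxy acetate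
Product: 25 target diacetate
Conditions: Ac2O, DMAP, Et3N, CH2Cl2, rt → 40 °C
Reagents that add atoms: acetic anhydride, CC(=O)OC(C)=O
Why: DMAP-catalysed acetylation of the tertiary C15 alcohol (and of any C13–OH freed by acyl migration in step 14) should give the diacetate without affecting the tertiary amine or the enone.

**Compound list**

1 | ethoxyacetylene | C#COCC | starting material
2 | 1-chloro-3-iodopropane | ClCCCI | starting material
3 | lithium ethoxyacetylide | [Li]C#COCC | intermediate
4 | 5-chloro-1-ethoxypent-1-yne | CCOC#CCCCCl | intermediate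
5 | acetyl chloride | CC(=O)Cl | starting material
6 | ketene | C=C=O | intermediate
7 | 2-(3-chloropropyl)-3-ethoxycyclobut-2-en-1-one | CCOC1=C(CCCCl)C(=O)C1 | intermediate
8 | 2-(3-chloropropyl)-3-ethoxycyclobut-2-en-1-ol (racemic, not isolated) | CCOC1=C(CCCCl)C(O)C1 | intermediate
9 | 2-(3-chloropropyl)cyclobut-2-en-1-one | O=C1CC=C1CCCCl | intermediate
10 | 3-methylbut-2-enal (prenal) | CC(C)=CC=O | starting material
11 | (E)-tert-butyldimethyl[(3-methylbuta-1,3-dien-1-yl)oxy]silane | CC(=C)/C=C/O[Si](C)(C)C(C)(C)C | intermediate
12 | cis-fused 5-(tert-butyldimethylsilyloxy)-6-(3-chloropropyl)-3-methylbicyclo[4.2.0]oct-3-en-7-one; OTBS cis to the ketone carbon on the adjacent ring-fusion carbon, trans to the chloropropyl chain | CC(C)(C)[Si](C)(C)O[C@H]1C=C(C)C[C@H]2CC(=O)[C@]21CCCCl | intermediate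
13 | but-3-yn-1-amine | C#CCCN | starting material
14 | N-(but-3-yn-1-yl)-2-(trimethylsilyl)ethanesulfonamide | C#CCCNS(=O)(=O)CC[Si](C)(C)C | intermediate
15 | N-(but-3-yn-1-yl)-N-methyl-2-(trimethylsilyl)ethanesulfonamide | C#CCCN(C)S(=O)(=O)CC[Si](C)(C)C | intermediate
16 | lithium acetylide of 15 | [Li]C#CCCN(C)S(=O)(=O)CC[Si](C)(C)C | intermediate
17 | alkynyl cyclobutanol: 12 with the ketone carbon (C5) converted into C(OH)(C≡C–CH2CH2–N(Me)SES), alkynyl group expected cis to the chloropropyl chain | CC(C)(C)[Si](C)(C)O[C@H]1C=C(C)C[C@H]2C[C@](O)(C#CCCN(C)S(=O)(=O)CC[Si](C)(C)C)[C@]21CCCCl | intermediate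
18 | diol: 17 with free C13–OH | O[C@H]1C=C(C)C[C@H]2C[C@](O)(C#CCCN(C)S(=O)(=O)CC[Si](C)(C)C)[C@]21CCCCl | intermediate
19 | epoxy diol: C14–C15 epoxide, oxygen cis to C13–OH | O[C@H]1[C@H]4O[C@@]4(C)C[C@H]2C[C@](O)(C#CCCN(C)S(=O)(=O)CC[Si](C)(C)C)[C@]21CCCCl | intermediate
20 | triol: C13–OH and tertiary C15–OH cis, C15 methyl trans | O[C@H]1C[C@@](C)(O)C[C@H]2C[C@](O)(C#CCCN(C)S(=O)(=O)CC[Si](C)(C)C)[C@]21CCCCl | intermediate
21 | C13 monoacetate of 20 | CC(=O)O[C@H]1C[C@@](C)(O)C[C@H]2C[C@](O)(C#CCCN(C)S(=O)(=O)CC[Si](C)(C)C)[C@]21CCCCl | intermediate
22 | cis-hydrindan-5-one with E-configured C4=C3 alkylidene bearing CH2CH2N(Me)SES, C12 3-chloropropyl, C13 acetate, C15 tertiary alcohol | CC(=O)O[C@H]1C[C@@](C)(O)C[C@H]2CC(=O)/C(=C/CCN(C)S(=O)(=O)CC[Si](C)(C)C)[C@]21CCCCl | intermediate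
23 | amino chloride: 22 with free NHMe | CC(=O)O[C@H]1C[C@@](C)(O)C[C@H]2CC(=O)/C(=C/CCNC)[C@]21CCCCl | intermediate
24 | tricyclic azonine, C13 acetate, C15 tertiary alcohol (15-O-deacetyl target) | CC(=O)O[C@H]1C[C@@](C)(O)C[C@H]2CC(=O)/C3=C/CCN(C)CCC[C@@]321 | intermediate
25 | target diacetate, (7S,12S,13S,15S), C3=C4 E | CC(=O)O[C@H]1C[C@@](C)(OC(C)=O)C[C@H]2CC(=O)/C3=C/CCN(C)CCC[C@@]321 | target

**Step count and risks**

Total steps: 15. Longest linear sequence: 12 steps (steps 1, 2, 3, 5, 8, 9, 10, 11, 12, 13, 14, 15).

Step 5 is the most likely to fail. The catalysed cycloaddition may show poor facial selectivity with the α-alkyl cyclobutenone, or it may leave the concerted path for a stepwise Mukaiyama–Michael addition with loss of the silyl group. The fallback replaces catalyst control by a covalent auxiliary on the diene. It sets out from 10 and 9. Prenal 10 is deprotonated with t-BuOK in THF at –78 °C and O-acylated with (R)-O-methylmandeloyl chloride to give the dienyl (R)-O-methylmandelate F1. Cycloaddition of F1 with 9 (thermal, or with BF3·OEt2 at low temperature) should give, under auxiliary control of the diene face and after purification to diastereomeric homogeneity, the mandelate cyclobutanone adduct F2. The organocerium reagent made from 15 (n-BuLi, then CeCl3, THF, –78 °C) adds to the ketone of F2 in the presence of the ester to give the alkynyl cyclobutanol mandelate F3. Methanolysis (K2CO3, MeOH) removes the auxiliary, and the route is rejoined at 18.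

Step 13 is the second risk. Activation of the internal alkyne by the gold catalyst may be slow, so that a 1,3-hydroxyl shift (Meyer–Schuster-type) or simple decomposition competes with the ring expansion. The fallback uses a stoichiometric halonium-induced semipinacol shift instead. It sets out from 21. N-Iodosuccinimide in CH2Cl2 at 0 °C should trigger the same anti 1,2-shift of C12 and give the β-iodo enone F4 (iodine cis to the C5 carbonyl, C2 cis to C12). Stereoretentive hydrodeiodination with Bu3SnH and Pd(PPh3)4 (zerovalent palladium) then gives 22, where the route is rejoined.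

Step 14 is the third risk. Intermolecular N-alkylation (oligomerisation) may outrun closure of the nine-membered ring, and the SN2 step cannot correct such errors. The fallback closes ring C by reversible C=N formation followed by reduction. It sets out from 22. Finkelstein exchange and Kornblum oxidation in one flask (NaI, NaHCO3, DMSO, 100 °C) convert the chloropropyl terminus into the C9 aldehyde F5. Removal of the SES group (Bu4NF, THF, 50 °C) gives the amino aldehyde F6, which is not isolated. Under high dilution it should equilibrate to the cyclic hemiaminal/iminium ion and is reduced with NaBH(OAc)3 and AcOH in 1,2-dichloroethane to 24, where the route is rejoined.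

Further compounds
F1 | step 5 | (E)-3-methylbuta-1,3-dien-1-yl (R)-2-methoxy-2-phenylacetate | CC(=C)/C=C/OC(=O)[C@H](OC)c1ccccc1
F2 | step 5 | (R)-O-methylmandelate analogue of 12 (ester oxygen at C13, same ring configuration as 12) | CO[C@H](c1ccccc1)C(=O)O[C@H]1C=C(C)C[C@H]2CC(=O)[C@]21CCCCl
F3 | step 5 | (R)-O-methylmandelate analogue of 17 | CO[C@H](c1ccccc1)C(=O)O[C@H]1C=C(C)C[C@H]2C[C@](O)(C#CCCN(C)S(=O)(=O)CC[Si](C)(C)C)[C@]21CCCCl
F4 | step 13 | 3-iodo analogue of 22 (iodine on C3 cis to the C5 carbonyl, C2 cis to C12) | CC(=O)O[C@H]1C[C@@](C)(O)C[C@H]2CC(=O)/C(=C(\I)/CCN(C)S(=O)(=O)CC[Si](C)(C)C)[C@]21CCCCl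
F5 | step 14 | C9 aldehyde analogue of 22 (3-oxopropyl chain on C12) | CC(=O)O[C@H]1C[C@@](C)(O)C[C@H]2CC(=O)/C(=C/CCN(C)S(=O)(=O)CC[Si](C)(C)C)[C@]21CCC=O
F6 | step 14 | amino aldehyde (F5 with free NHMe, not isolated) | CC(=O)O[C@H]1C[C@@](C)(O)C[C@H]2CC(=O)/C(=C/CCNC)[C@]21CCC=O
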